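**Time of reading.** At 3.0 min the flask is read, and two earlier runs with the same c(substrate) and partner but with less and more catalyst bracket it.

the same everywhere: substrate 0.050 M

| run | partner | free catalyst | remark | time |
|---|---|---|---|---|
| grey | 0.50 equiv | 4.5 mol% | run made earlier |  |
| amber | 0.50 equiv | 18 mol% | run made earlier |  |
| flask | 0.500 equiv | 9.1 mol% |  | 3.0 min |

| run | time / min | substrate / % | over-reaction product / % | catalyst intermediate B / % | target / % | catalyst intermediate D / % | catalyst intermediate A / % |
|---|---|---|---|---|---|---|---|
| grey | 0.250 | 99 | 3 | 1 | 0 | 1 | 0 |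
| grey | 0.833 | 98 | 0 | 4 | 3 | 0 | 0 |
| grey | 1.33 | 94 | 3 | 1 | 2 | 1 | 0 |
| grey | 2.00 | 92 | 4 | 5 | 5 | 3 | 0 |
| grey | 3.00 | 89 | 0 | 6 | 6 | 2 | 1 |
| amber | 0.667 | 87 | 1 | 6 | 1 | 0 | 5 |
| amber | 1.33 | 79 | 0 | 10 | 7 | 2 | 3 |
| amber | 2.00 | 73 | 2 | 10 | 10 | 1 | 1 |
| amber | 2.50 | 67 | 2 | 13 | 15 | 1 | 6 |
| amber | 3.00 | 71 | 2 | 10 | 20 | 2 | 0 |

(readings scatter by 2 percentage points)



- the largest share of what was charged as substrate, at 3.0 min belongs to (target / catalyst intermediate B / catalyst intermediate D / over-reaction product / catalyst intermediate A / substrate)
- the largest share itself, whichever of these holds it, in percent of the substrate charged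

**One number.** I fold the charges into N, the substrate consumed per catalyst charged at that time: a turnover number that also counts catalyst-bound substrate. The readings at that time give 2.44 in the grey run and 1.61 in the amber run. These are readings with their scatter; grey stands higher than amber, so I do not carry one N across both loadings. The flask's loading is twice grey and half amber, so I take their geometric mean, N = 1.98 for the flask. My estimate is therefore 18.1 % consumed and 81.9 % left. I expect substrate to hold the largest share, because the estimate left is more than the whole estimate consumed.

**The forecast.** It says substrate, at 82 %: “Four times the catalyst therefore gives about 2.8 times the conversion”. It rests on the same readings as my reckoning, so their agreement checks nothing.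

**The result.** The flask gives substrate at 81.9 %, more than target at 10.0 %.

    partner → decomposed reagent (k = 0.00240 s⁻¹)
    catalyst intermediate C → catalyst intermediate D (k = 0.0890 s⁻¹)
    catalyst intermediate A → catalyst intermediate B (k = 0.0860 s⁻¹)
    catalyst intermediate D → free catalyst + target (k = 0.0800 s⁻¹)
    partner + catalyst intermediate B ⇌ catalyst intermediate C (K = 85.0 M⁻¹, k = 1.10 M⁻¹ s⁻¹)
    partner + target → over-reaction product (k = 0.0580 M⁻¹ s⁻¹)
    substrate + free catalyst ⇌ catalyst intermediate A (K = 32.0 M⁻¹, k = 1.40 M⁻¹ s⁻¹)

**Still moving.** The flask's N comes to 1.99, level with my 1.98. A neighbour flask at c(substrate) 0.020 M, with the same equivalents and loadings, stands at 88.6 % substrate, so its N is 1.25, less than 1.98. The flask is not at rest at 3.0 min: at 30.0 min substrate is 67.2 %, target 21.4 %, partner 0 % of its charge, and catalyst intermediate B >99.9 % of the catalyst charged.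

The readings were computed with made-up constants; noise was put on by code.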